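**Retrosynthetic overview** (indene numbering: C1 Et, C2 C=O, C3 Me, C3a, C4 CO2H/Et, C5 styryl/Et, C6=C7 Me, C7a)
1. The acid comes from its allyl ester and the C2 ketone from a C2 silyl ether, so the endgame is desilylation, oxidation and deallylation.
2. Both rings are cut at once: C3a–C7a and C4–C5 come from an intramolecular Diels–Alder reaction of a linear (E,E,E)-styryl triene tethered to an (E)-2-ethyl enoate.
3. The dienophile comes from a Wittig reaction at C3a; the triene comes from Wittig, Wittig and Horner–Wadsworth–Emmons olefinations starting at C7a.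
4. The C1–C2 bond joins the two chiral fragments in an Evans syn-aldol between an (R)-4-benzyl-3-butanoyl oxazolidinone and an (S)-Roche-ester aldehyde; this fixes C1 and C3.
5. Ring order: the chain stays acyclic until the cycloaddition, where the five- and six-membered rings form together.

Assumption: the SMILES is read as the trans-fused (1S,3S,3aR,4R,5S,7aR) acid with an (E)-styryl group; TBS = tert-butyldimethylsilyl, TBSO = its ether.

**Step 1**
Reactants: 1 (R)-4-benzyl-1,3-oxazolidin-2-one; 2 butanoyl chloride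
Product: 4 (R)-4-benzyl-3-butanoyl-1,3-oxazolidin-2-one, via lithium oxazolidinide 3 (not isolated)
Conditions: n-BuLi, THF, −78 °C; then 2, −78 to 0 °C
Reagents that add atoms: none
Why: Nucleophilic acyl substitution of the acid chloride by the lithiated carbamate nitrogen is clean and leaves the benzyl-bearing stereocentre untouched.

**Step 2**
Reactants: 5 methyl (S)-3-hydroxy-2-methylpropanoate
Product: 6 methyl (S)-3-(TBSO)-2-methylpropanoate
Conditions: TBSCl, imidazole, CH2Cl2, 0 °C to rt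
Reagents that add atoms: tert-butyldimethylsilyl chloride (TBSCl), CC(C)(C)[Si](C)(C)Cl
Why: Imidazole-promoted silyl ether formation masks the primary alcohol without touching the epimerisable α-centre.

**Step 3**
Reactants: 6 methyl (S)-3-(TBSO)-2-methylpropanoate
Product: 7 (R)-3-(TBSO)-2-methylpropan-1-ol
Conditions: i-Bu2AlH (2.5 equiv), CH2Cl2, −78 to 0 °C; aq. KNaC4H4O6
Reagents that add atoms: none
Why: Full ester reduction to the alcohol avoids the variable over-reduction of a direct ester-to-aldehyde stop and does not affect the stereocentre (the descriptor changes only through priorities).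

**Step 4**
Reactants: 7 (R)-3-(TBSO)-2-methylpropan-1-ol
Product: 8 (S)-3-(TBSO)-2-methylpropanal
Conditions: Dess–Martin periodinane, pyridine, CH2Cl2, 0 °C to rt; used crude at once
Reagents that add atoms: none
Why: Dess–Martin oxidation under buffered, non-enolising conditions gives the configurationally labile α-methyl aldehyde without racemisation.

**Step 5**
Reactants: 4 (R)-4-benzyl-3-butanoyl-1,3-oxazolidin-2-one; 8 (S)-3-(TBSO)-2-methylpropanal
Product: 11 (R)-4-benzyl-3-[(2R,3S,4S)-5-(TBSO)-2-ethyl-3-hydroxy-4-methylpentanoyl]-1,3-oxazolidin-2-one, via Z-boron enolate 9 (not isolated), via boron aldolate 10 (not isolated)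
Conditions: Bu2BOTf, i-Pr2NEt, CH2Cl2, 0 °C; 8, −78 to 0 °C; MeOH, aq. NaH2PO4/Na2HPO4 (pH 7), 30% H2O2, 0 °C
Reagents that add atoms: none
Why: Evans syn-aldol in which the Z-dibutylboron enolate reacts through a Zimmerman–Traxler chair whose enolate face is dictated by the (R)-benzyl auxiliary, setting (2R,3S) (the C1 ethyl centre and the C2 oxygen), a sense that is also the favoured anti-Felkin addition to the (S)-aldehyde whose centre becomes C3.

**Step 6**
Reactants: 11 (R)-4-benzyl-3-[(2R,3S,4S)-5-(TBSO)-2-ethyl-3-hydroxy-4-methylpentanoyl]-1,3-oxazolidin-2-one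
Product: 12 (R)-4-benzyl-3-[(2R,3S,4S)-3,5-bis(TBSO)-2-ethyl-4-methylpentanoyl]-1,3-oxazolidin-2-one
Conditions: TBSOTf, 2,6-lutidine, CH2Cl2, −78 to 0 °C
Reagents that add atoms: tert-butyldimethylsilyl trifluoromethanesulfonate (TBSOTf), CC(C)(C)[Si](C)(C)OS(=O)(=O)C(F)(F)F
Why: Silylation with the reactive silyl triflate protects the hindered secondary alcohol and blocks retro-aldol cleavage later.

**Step 7**
Reactants: 12 (R)-4-benzyl-3-[(2R,3S,4S)-3,5-bis(TBSO)-2-ethyl-4-methylpentanoyl]-1,3-oxazolidin-2-one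
Product: 13 (2S,3S,4S)-3,5-bis(TBSO)-2-ethyl-4-methylpentan-1-ol
Conditions: LiBH4, H2O (1 equiv), Et2O, 0 °C
Reagents that add atoms: none
Why: Reductive cleavage of the imide by hydride attack at the exocyclic carbonyl releases the recoverable auxiliary and the primary alcohol without epimerising the α-centre.

**Step 8**
Reactants: 13 (2S,3S,4S)-3,5-bis(TBSO)-2-ethyl-4-methylpentan-1-ol
Product: 14 (2R,3S,4S)-3,5-bis(TBSO)-2-ethyl-4-methylpentanal
Conditions: Dess–Martin periodinane, pyridine, CH2Cl2, 0 °C to rt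
Reagents that add atoms: none
Why: Dess–Martin oxidation gives the α-branched aldehyde (future C7a) under non-basic conditions that keep C1 intact.

**Step 9**
Reactants: 14 (2R,3S,4S)-3,5-bis(TBSO)-2-ethyl-4-methylpentanal; 15 ethyl 2-(triphenylphosphoranylidene)propanoate
Product: 16 ethyl (2E,4S,5R,6S)-5,7-bis(TBSO)-4-ethyl-2,6-dimethylhept-2-enoate
Conditions: toluene, 80 °C
Reagents that add atoms: none
Why: Wittig olefination with a stabilised α-methyl ylide is reliably E-selective with α-branched aldehydes and installs C7 with its methyl group.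

**Step 10**
Reactants: 16 ethyl (2E,4S,5R,6S)-5,7-bis(TBSO)-4-ethyl-2,6-dimethylhept-2-enoate
Product: 17 (2E,4S,5R,6S)-5,7-bis(TBSO)-4-ethyl-2,6-dimethylhept-2-en-1-ol
Conditions: i-Bu2AlH, CH2Cl2, −78 °C; aq. KNaC4H4O6
Reagents that add atoms: none
Why: 1,2-Reduction of the enoate at low temperature gives the allylic alcohol while silyl ethers are inert.

**Step 11**
Reactants: 17 (2E,4S,5R,6S)-5,7-bis(TBSO)-4-ethyl-2,6-dimethylhept-2-en-1-ol
Product: 18 (2E,4S,5R,6S)-5,7-bis(TBSO)-4-ethyl-2,6-dimethylhept-2-enal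
Conditions: MnO2, CH2Cl2, rt
Reagents that add atoms: none
Why: MnO2 oxidises the allylic alcohol chemoselectively to the enal without E/Z isomerisation or over-oxidation.

**Step 12**
Reactants: 19 2-bromobutanoic acid (racemic); 20 prop-2-en-1-ol
Product: 21 prop-2-en-1-yl 2-bromobutanoate (racemic)
Conditions: TsOH·H2O (cat.), toluene, reflux, Dean–Stark
Reagents that add atoms: none
Why: Fischer esterification driven by azeotropic water removal gives the allyl ester that later allows non-hydrolytic release of the hindered acid.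

**Step 13**
Reactants: 21 prop-2-en-1-yl 2-bromobutanoate; 22 triphenylphosphine
Product: 24 prop-2-en-1-yl 2-(triphenylphosphoranylidene)butanoate, via phosphonium bromide 23 (not isolated)
Conditions: toluene, 90 °C; then CH2Cl2, 1 M aq. NaOH, 0 °C
Reagents that add atoms: none
Why: SN2 alkylation of the phosphine by the α-bromo ester followed by deprotonation of the acidic α-C–H gives the bench-stable stabilised Wittig ylide.

**Step 14**
Reactants: 18 (2E,4S,5R,6S)-5,7-bis(TBSO)-4-ethyl-2,6-dimethylhept-2-enal; 24 prop-2-en-1-yl 2-(triphenylphosphoranylidene)butanoate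
Product: 25 prop-2-en-1-yl (2E,4E,6S,7R,8S)-7,9-bis(TBSO)-2,6-diethyl-4,8-dimethylnona-2,4-dienoate
Conditions: toluene, 100 °C
Reagents that add atoms: none
Why: Wittig olefination with the stabilised α-ethyl ylide gives the (2E,4E)-dienoate, placing the ethyl group cis and the carboxyl carbon trans to the chain at the future C5.

**Step 15**
Reactants: 25 prop-2-en-1-yl (2E,4E,6S,7R,8S)-7,9-bis(TBSO)-2,6-diethyl-4,8-dimethylnona-2,4-dienoate
Product: 26 (2E,4E,6S,7R,8S)-7,9-bis(TBSO)-2,6-diethyl-4,8-dimethylnona-2,4-dien-1-ol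
Conditions: i-Bu2AlH, CH2Cl2, −78 °C; aq. KNaC4H4O6
Reagents that add atoms: none
Why: 1,2-Reduction of the dienoate gives the dienol without touching the diene geometry or the silyl ethers.

**Step 16**
Reactants: 26 (2E,4E,6S,7R,8S)-7,9-bis(TBSO)-2,6-diethyl-4,8-dimethylnona-2,4-dien-1-ol
Product: 27 (2E,4E,6S,7R,8S)-7,9-bis(TBSO)-2,6-diethyl-4,8-dimethylnona-2,4-dienal
Conditions: MnO2, CH2Cl2, rt
Reagents that add atoms: none
Why: Allylic oxidation with MnO2 gives the dienal cleanly and leaves the remote stereocentres alone.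

**Step 17**
Reactants: 27 (2E,4E,6S,7R,8S)-7,9-bis(TBSO)-2,6-diethyl-4,8-dimethylnona-2,4-dienal; 28 diethyl benzylphosphonate
Product: 30 [(1E,3E,5E,7S,8R,9S)-8,10-bis(TBSO)-3,7-diethyl-5,9-dimethyldeca-1,3,5-trien-1-yl]benzene, via sodium phosphonate carbanion 29 (not isolated)
Conditions: NaH, THF, 0 °C; then 27, 0 °C to rt
Reagents that add atoms: none
Why: Horner–Wadsworth–Emmons olefination with the benzylphosphonate anion gives the (E)-styryl double bond with high selectivity, and the aldehyde has no α-hydrogen to enolise.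

**Step 18**
Reactants: 30 [(1E,3E,5E,7S,8R,9S)-8,10-bis(TBSO)-3,7-diethyl-5,9-dimethyldeca-1,3,5-trien-1-yl]benzene
Product: 31 (2S,3R,4S,5E,7E,9E)-3-(TBSO)-4,8-diethyl-2,6-dimethyl-10-phenyldeca-5,7,9-trien-1-ol
Conditions: HF·pyridine, pyridine, THF, 0 °C to rt
Reagents that add atoms: none
Why: Selective desilylation, because buffered HF·pyridine cleaves the unhindered primary silyl ether much faster than the secondary one flanked by two branched carbons.

**Step 19**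
Reactants: 31 (2S,3R,4S,5E,7E,9E)-3-(TBSO)-4,8-diethyl-2,6-dimethyl-10-phenyldeca-5,7,9-trien-1-ol
Product: 32 (2R,3R,4S,5E,7E,9E)-3-(TBSO)-4,8-diethyl-2,6-dimethyl-10-phenyldeca-5,7,9-trienal
Conditions: Dess–Martin periodinane, pyridine, CH2Cl2, 0 °C
Reagents that add atoms: none
Why: Buffered Dess–Martin oxidation gives the α-methyl aldehyde (future C3a) without epimerising C3 or harming the triene.

**Step 20**
Reactants: 32 (2R,3R,4S,5E,7E,9E)-3-(TBSO)-4,8-diethyl-2,6-dimethyl-10-phenyldeca-5,7,9-trienal; 24 prop-2-en-1-yl 2-(triphenylphosphoranylidene)butanoate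
Product: 34 prop-2-en-1-yl (1S,2S,3S,3aR,4R,5S,7aR)-2-(TBSO)-1,4,5-triethyl-3,7-dimethyl-5-[(E)-2-phenylethenyl]-2,3,3a,4,5,7a-hexahydro-1H-indene-4-carboxylate, via tetraene ester 33 (not isolated)
Conditions: toluene, 60 °C; then BHT (cat.), 110 °C
Reagents that add atoms: none
Why: The Wittig reaction gives the (E)-2-ethyl enoate, and the tethered (E,E)-diene then undergoes an intramolecular Diels–Alder reaction through the ester-endo transition state in which H1 and H3 lie in the diene and dienophile planes to avoid allylic 1,3-strain with the C7 methyl and C4 ethyl groups, so the matched C1 and C3 centres set C3a, C4, C5 and C7a with a trans ring fusion as both rings close.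

**Step 21**
Reactants: 34 prop-2-en-1-yl (1S,2S,3S,3aR,4R,5S,7aR)-2-(TBSO)-1,4,5-triethyl-3,7-dimethyl-5-[(E)-2-phenylethenyl]-2,3,3a,4,5,7a-hexahydro-1H-indene-4-carboxylate
Product: 35 prop-2-en-1-yl (1S,2S,3S,3aR,4R,5S,7aR)-1,4,5-triethyl-2-hydroxy-3,7-dimethyl-5-[(E)-2-phenylethenyl]-2,3,3a,4,5,7a-hexahydro-1H-indene-4-carboxylate
Conditions: HF·pyridine, THF, rt (40 °C if slow)
Reagents that add atoms: none
Why: Fluoride-mediated desilylation under acidic, non-nucleophilic conditions frees the C2 alcohol without forming an alkoxide, so the allyl ester is not attacked.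

**Step 22**
Reactants: 35 prop-2-en-1-yl (1S,2S,3S,3aR,4R,5S,7aR)-1,4,5-triethyl-2-hydroxy-3,7-dimethyl-5-[(E)-2-phenylethenyl]-2,3,3a,4,5,7a-hexahydro-1H-indene-4-carboxylate
Product: 36 prop-2-en-1-yl (1S,3S,3aR,4R,5S,7aR)-1,4,5-triethyl-3,7-dimethyl-2-oxo-5-[(E)-2-phenylethenyl]-2,3,3a,4,5,7a-hexahydro-1H-indene-4-carboxylate
Conditions: Dess–Martin periodinane, pyridine, CH2Cl2, rt
Reagents that add atoms: none
Why: Dess–Martin oxidation gives the C2 ketone under near-neutral conditions, and the α-centres C1 and C3 already carry their alkyl groups trans to the adjacent ring bonds, so no epimerisation is expected.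

**Step 23**
Reactants: 36 prop-2-en-1-yl (1S,3S,3aR,4R,5S,7aR)-1,4,5-triethyl-3,7-dimethyl-2-oxo-5-[(E)-2-phenylethenyl]-2,3,3a,4,5,7a-hexahydro-1H-indene-4-carboxylate
Product: 37 (1S,3S,3aR,4R,5S,7aR)-1,4,5-triethyl-3,7-dimethyl-2-oxo-5-[(E)-2-phenylethenyl]-2,3,3a,4,5,7a-hexahydro-1H-indene-4-carboxylic acid
Conditions: Pd(PPh3)4 (5 mol %), morpholine, THF, rt; dilute aq. citric acid work-up
Reagents that add atoms: none
Why: Tsuji–Trost deallylation, in which the zerovalent palladium complex ionises the allyl ester to a π-allyl species that morpholine captures, frees the neopentyl-type acid that hydrolysis could not reach and touches no stereocentre.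

**Compound list**
1 | (R)-4-benzyl-1,3-oxazolidin-2-one | O=C1N[C@H](Cc2ccccc2)CO1 | starting material
2 | butanoyl chloride | CCCC(=O)Cl | starting material
3 | lithium (R)-4-benzyl-2-oxo-1,3-oxazolidin-3-ide | [Li+].O=C1[N-][C@H](Cc2ccccc2)CO1 | intermediate
4 | (R)-4-benzyl-3-butanoyl-1,3-oxazolidin-2-one | CCCC(=O)N1[C@H](Cc2ccccc2)COC1=O | intermediate
5 | methyl (S)-3-hydroxy-2-methylpropanoate | COC(=O)[C@@H](C)CO | starting material
6 | methyl (S)-3-(TBSO)-2-methylpropanoate | COC(=O)[C@@H](C)CO[Si](C)(C)C(C)(C)C | intermediate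
7 | (R)-3-(TBSO)-2-methylpropan-1-ol | OC[C@@H](C)CO[Si](C)(C)C(C)(C)C | intermediate
8 | (S)-3-(TBSO)-2-methylpropanal | O=C[C@@H](C)CO[Si](C)(C)C(C)(C)C | intermediate
9 | (R)-4-benzyl-3-[(1Z)-1-[(dibutylboranyl)oxy]but-1-en-1-yl]-1,3-oxazolidin-2-one (Z-boron enolate) | CC/C=C(\OB(CCCC)CCCC)N1[C@H](Cc2ccccc2)COC1=O | intermediate
10 | (R)-4-benzyl-3-[(2R,3S,4S)-5-(TBSO)-3-[(dibutylboranyl)oxy]-2-ethyl-4-methylpentanoyl]-1,3-oxazolidin-2-one (boron aldolate) | CC[C@@H](C(=O)N1[C@H](Cc2ccccc2)COC1=O)[C@@H](OB(CCCC)CCCC)[C@@H](C)CO[Si](C)(C)C(C)(C)C | intermediate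
11 | (R)-4-benzyl-3-[(2R,3S,4S)-5-(TBSO)-2-ethyl-3-hydroxy-4-methylpentanoyl]-1,3-oxazolidin-2-one | CC[C@@H](C(=O)N1[C@H](Cc2ccccc2)COC1=O)[C@@H](O)[C@@H](C)CO[Si](C)(C)C(C)(C)C | intermediate
12 | (R)-4-benzyl-3-[(2R,3S,4S)-3,5-bis(TBSO)-2-ethyl-4-methylpentanoyl]-1,3-oxazolidin-2-one | CC[C@@H](C(=O)N1[C@H](Cc2ccccc2)COC1=O)[C@@H](O[Si](C)(C)C(C)(C)C)[C@@H](C)CO[Si](C)(C)C(C)(C)C | intermediate
13 | (2S,3S,4S)-3,5-bis(TBSO)-2-ethyl-4-methylpentan-1-ol | CC[C@@H](CO)[C@@H](O[Si](C)(C)C(C)(C)C)[C@@H](C)CO[Si](C)(C)C(C)(C)C | intermediate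
14 | (2R,3S,4S)-3,5-bis(TBSO)-2-ethyl-4-methylpentanal | CC[C@@H](C=O)[C@@H](O[Si](C)(C)C(C)(C)C)[C@@H](C)CO[Si](C)(C)C(C)(C)C | intermediate
15 | ethyl 2-(triphenylphosphoranylidene)propanoate | CCOC(=O)C(C)=P(c1ccccc1)(c1ccccc1)c1ccccc1 | starting material
16 | ethyl (2E,4S,5R,6S)-5,7-bis(TBSO)-4-ethyl-2,6-dimethylhept-2-enoate | CC[C@@H](/C=C(\C)C(=O)OCC)[C@@H](O[Si](C)(C)C(C)(C)C)[C@@H](C)CO[Si](C)(C)C(C)(C)C | intermediate
17 | (2E,4S,5R,6S)-5,7-bis(TBSO)-4-ethyl-2,6-dimethylhept-2-en-1-ol | CC[C@@H](/C=C(\C)CO)[C@@H](O[Si](C)(C)C(C)(C)C)[C@@H](C)CO[Si](C)(C)C(C)(C)C | intermediate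
18 | (2E,4S,5R,6S)-5,7-bis(TBSO)-4-ethyl-2,6-dimethylhept-2-enal | CC[C@@H](/C=C(\C)C=O)[C@@H](O[Si](C)(C)C(C)(C)C)[C@@H](C)CO[Si](C)(C)C(C)(C)C | intermediate
19 | 2-bromobutanoic acid (racemic) | CCC(Br)C(=O)O | starting material
20 | prop-2-en-1-ol (allyl alcohol) | C=CCO | starting material
21 | prop-2-en-1-yl 2-bromobutanoate (racemic) | CCC(Br)C(=O)OCC=C | intermediate
22 | triphenylphosphine | c1ccc(cc1)P(c1ccccc1)c1ccccc1 | starting material
23 | [1-(prop-2-en-1-yloxy)-1-oxobutan-2-yl]triphenylphosphonium bromide | CCC(C(=O)OCC=C)[P+](c1ccccc1)(c1ccccc1)c1ccccc1.[Br-] | intermediate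
24 | prop-2-en-1-yl 2-(triphenylphosphoranylidene)butanoate | CCC(C(=O)OCC=C)=P(c1ccccc1)(c1ccccc1)c1ccccc1 | intermediate
25 | prop-2-en-1-yl (2E,4E,6S,7R,8S)-7,9-bis(TBSO)-2,6-diethyl-4,8-dimethylnona-2,4-dienoate | CC[C@@H](/C=C(\C)/C=C(\CC)C(=O)OCC=C)[C@@H](O[Si](C)(C)C(C)(C)C)[C@@H](C)CO[Si](C)(C)C(C)(C)C | intermediate
26 | (2E,4E,6S,7R,8S)-7,9-bis(TBSO)-2,6-diethyl-4,8-dimethylnona-2,4-dien-1-ol | CC[C@@H](/C=C(\C)/C=C(\CC)CO)[C@@H](O[Si](C)(C)C(C)(C)C)[C@@H](C)CO[Si](C)(C)C(C)(C)C | intermediate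
27 | (2E,4E,6S,7R,8S)-7,9-bis(TBSO)-2,6-diethyl-4,8-dimethylnona-2,4-dienal | CC[C@@H](/C=C(\C)/C=C(\CC)C=O)[C@@H](O[Si](C)(C)C(C)(C)C)[C@@H](C)CO[Si](C)(C)C(C)(C)C | intermediate
28 | diethyl benzylphosphonate | CCOP(=O)(Cc1ccccc1)OCC | starting material
29 | sodium (diethoxyphosphoryl)(phenyl)methanide | [Na+].CCOP(=O)([CH-]c1ccccc1)OCC | intermediate
30 | [(1E,3E,5E,7S,8R,9S)-8,10-bis(TBSO)-3,7-diethyl-5,9-dimethyldeca-1,3,5-trien-1-yl]benzene | CC[C@@H](/C=C(\C)/C=C(\CC)/C=C/c1ccccc1)[C@@H](O[Si](C)(C)C(C)(C)C)[C@@H](C)CO[Si](C)(C)C(C)(C)C | intermediate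
31 | (2S,3R,4S,5E,7E,9E)-3-(TBSO)-4,8-diethyl-2,6-dimethyl-10-phenyldeca-5,7,9-trien-1-ol | CC[C@@H](/C=C(\C)/C=C(\CC)/C=C/c1ccccc1)[C@@H](O[Si](C)(C)C(C)(C)C)[C@@H](C)CO | intermediate
32 | (2R,3R,4S,5E,7E,9E)-3-(TBSO)-4,8-diethyl-2,6-dimethyl-10-phenyldeca-5,7,9-trienal | CC[C@@H](/C=C(\C)/C=C(\CC)/C=C/c1ccccc1)[C@@H](O[Si](C)(C)C(C)(C)C)[C@@H](C)C=O | intermediate
33 | prop-2-en-1-yl (2E,4S,5S,6S,7E,9E,11E)-5-(TBSO)-2,6,10-triethyl-4,8-dimethyl-12-phenyldodeca-2,7,9,11-tetraenoate | CC[C@@H](/C=C(\C)/C=C(\CC)/C=C/c1ccccc1)[C@@H](O[Si](C)(C)C(C)(C)C)[C@@H](C)/C=C(\CC)C(=O)OCC=C | intermediate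
34 | prop-2-en-1-yl (1S,2S,3S,3aR,4R,5S,7aR)-2-(TBSO)-1,4,5-triethyl-3,7-dimethyl-5-[(E)-2-phenylethenyl]-2,3,3a,4,5,7a-hexahydro-1H-indene-4-carboxylate | CC[C@@H]1[C@@H](O[Si](C)(C)C(C)(C)C)[C@@H](C)[C@H]2[C@H]1C(C)=C[C@@](/C=C/c1ccccc1)(CC)[C@]2(CC)C(=O)OCC=C | intermediate
35 | prop-2-en-1-yl (1S,2S,3S,3aR,4R,5S,7aR)-1,4,5-triethyl-2-hydroxy-3,7-dimethyl-5-[(E)-2-phenylethenyl]-2,3,3a,4,5,7a-hexahydro-1H-indene-4-carboxylate | CC[C@@H]1[C@@H](O)[C@@H](C)[C@H]2[C@H]1C(C)=C[C@@](/C=C/c1ccccc1)(CC)[C@]2(CC)C(=O)OCC=C | intermediate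
36 | prop-2-en-1-yl (1S,3S,3aR,4R,5S,7aR)-1,4,5-triethyl-3,7-dimethyl-2-oxo-5-[(E)-2-phenylethenyl]-2,3,3a,4,5,7a-hexahydro-1H-indene-4-carboxylate | CC[C@@H]1C(=O)[C@@H](C)[C@H]2[C@H]1C(C)=C[C@@](/C=C/c1ccccc1)(CC)[C@]2(CC)C(=O)OCC=C | intermediate
37 | (1S,3S,3aR,4R,5S,7aR)-1,4,5-triethyl-3,7-dimethyl-2-oxo-5-[(E)-2-phenylethenyl]-2,3,3a,4,5,7a-hexahydro-1H-indene-4-carboxylic acid | CC[C@@H]1C(=O)[C@@H](C)[C@H]2[C@H]1C(C)=C[C@@](/C=C/c1ccccc1)(CC)[C@]2(CC)C(=O)O | target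

**Totals**
Total step count: 23. Longest linear sequence: 20 steps (5 to 37 through steps 2–11 and 14–23).

**Steps most likely to fail, with fallbacks**

Step 14: the Wittig reaction of the α-methyl enal 18 with the bulky α-ethyl ylide 24 may be slow and lose E-selectivity. The fallback sets out from 18 and returns at 30, bypassing steps 14 to 17. A dibromo-olefination of 18 (CBr4, PPh3, CH2Cl2, 0 °C) gives the 1,1-dibromodiene F1. A Suzuki coupling with (E)-2-phenylethenylboronic acid (Pd2(dba)3, tri(2-furyl)phosphine, aq. Cs2CO3, THF, rt) replaces only the bromine trans to the chain and gives the (Z)-bromotriene F2. A Negishi coupling with EtZnCl (Pd(P(t-Bu)3)2, THF, rt) then installs the ethyl group with retention and gives 30, so both alkene geometries come from stereospecific cross-coupling instead of carbonyl olefination.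

Step 18: discrimination between the two silyl ethers may be incomplete, or the triene may suffer under HF. The fallback sets out from 30 and returns at 35, avoiding both the selective and the late desilylation. Both silyl groups are removed (Bu4NF, THF) to give the diol F3. Only the primary alcohol is oxidised with TEMPO (cat.)/PhI(OAc)2 in CH2Cl2 to give the hydroxy aldehyde F4. A Wittig reaction with 24 (toluene, 60 °C) gives the hydroxy tetraene ester F5, which on heating to 110 °C undergoes the same cycloaddition and gives 35.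

Step 20: the thermal cycloaddition of the enoate may be sluggish at the fully substituted diene terminus or give isomer mixtures. The fallback sets out from 33 (isolated after the 60 °C stage) and returns at 34. Reduction with i-Bu2AlH (CH2Cl2, −78 °C) gives the allylic alcohol F6 and MnO2 oxidation gives the enal F7, a much stronger dienophile. It cyclises at or below rt (Me2AlCl, CH2Cl2, −78 °C if needed) to the bicyclic aldehyde F8. Pinnick oxidation (NaClO2, NaH2PO4, 2-methylbut-2-ene, t-BuOH/H2O) gives the acid F9, and O-alkylation with allyl bromide (K2CO3, DMF) gives 34.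

**Further compounds**
F1 | step 14 | (3E,5S,6R,7S)-1,1-dibromo-6,8-bis(TBSO)-5-ethyl-3,7-dimethylocta-1,3-diene | CC[C@@H](/C=C(\C)C=C(Br)Br)[C@@H](O[Si](C)(C)C(C)(C)C)[C@@H](C)CO[Si](C)(C)C(C)(C)C
F2 | step 14 | [(1E,3Z,5E,7S,8R,9S)-3-bromo-8,10-bis(TBSO)-7-ethyl-5,9-dimethyldeca-1,3,5-trien-1-yl]benzene | CC[C@@H](/C=C(\C)/C=C(\Br)/C=C/c1ccccc1)[C@@H](O[Si](C)(C)C(C)(C)C)[C@@H](C)CO[Si](C)(C)C(C)(C)C
F3 | step 18 | (2S,3R,4S,5E,7E,9E)-4,8-diethyl-2,6-dimethyl-10-phenyldeca-5,7,9-triene-1,3-diol | CC[C@@H](/C=C(\C)/C=C(\CC)/C=C/c1ccccc1)[C@@H](O)[C@@H](C)CO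
F4 | step 18 | (2R,3R,4S,5E,7E,9E)-4,8-diethyl-3-hydroxy-2,6-dimethyl-10-phenyldeca-5,7,9-trienal | CC[C@@H](/C=C(\C)/C=C(\CC)/C=C/c1ccccc1)[C@@H](O)[C@@H](C)C=O
F5 | step 18 | prop-2-en-1-yl (2E,4S,5S,6S,7E,9E,11E)-2,6,10-triethyl-5-hydroxy-4,8-dimethyl-12-phenyldodeca-2,7,9,11-tetraenoate | CC[C@@H](/C=C(\C)/C=C(\CC)/C=C/c1ccccc1)[C@@H](O)[C@@H](C)/C=C(\CC)C(=O)OCC=C
F6 | step 20 | (2E,4S,5S,6S,7E,9E,11E)-5-(TBSO)-2,6,10-triethyl-4,8-dimethyl-12-phenyldodeca-2,7,9,11-tetraen-1-ol | CC[C@@H](/C=C(\C)/C=C(\CC)/C=C/c1ccccc1)[C@@H](O[Si](C)(C)C(C)(C)C)[C@@H](C)/C=C(\CC)CO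
F7 | step 20 | (2E,4S,5S,6S,7E,9E,11E)-5-(TBSO)-2,6,10-triethyl-4,8-dimethyl-12-phenyldodeca-2,7,9,11-tetraenal | CC[C@@H](/C=C(\C)/C=C(\CC)/C=C/c1ccccc1)[C@@H](O[Si](C)(C)C(C)(C)C)[C@@H](C)/C=C(\CC)C=O
F8 | step 20 | (1S,2S,3S,3aR,4R,5S,7aR)-2-(TBSO)-1,4,5-triethyl-3,7-dimethyl-5-[(E)-2-phenylethenyl]-2,3,3a,4,5,7a-hexahydro-1H-indene-4-carbaldehyde | CC[C@@H]1[C@@H](O[Si](C)(C)C(C)(C)C)[C@@H](C)[C@H]2[C@H]1C(C)=C[C@@](/C=C/c1ccccc1)(CC)[C@]2(CC)C=O
F9 | step 20 | (1S,2S,3S,3aR,4R,5S,7aR)-2-(TBSO)-1,4,5-triethyl-3,7-dimethyl-5-[(E)-2-phenylethenyl]-2,3,3a,4,5,7a-hexahydro-1H-indene-4-carboxylic acid | CC[C@@H]1[C@@H](O[Si](C)(C)C(C)(C)C)[C@@H](C)[C@H]2[C@H]1C(C)=C[C@@](/C=C/c1ccccc1)(CC)[C@]2(CC)C(=O)O
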